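## Retrosynthetic overview
- The target is the open hydroxy-enal. Ring B is closed last by an intramolecular aldol/dehydration of an aryl aldehyde (C4) onto a succinate (C3), which gives the C3=C4 enoate. The enoate is then taken to the enal by diol formation and selective allylic oxidation.
- The diarylmethine C1–C8a bond and the C1 stereocentre come from an aromatic Claisen [3,3] rearrangement. The migrating oxygen ends up as C8–O (later OMe), and the only free ortho site is C8a.
- The Claisen substrate is a D-malate-derived (E)-arylidene α-aryloxy succinate. The malate C–O stereocentre is transferred to C1 through a chair transition state. C2 is equilibrated to trans late in the route.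
- Only ring B is formed, after the Claisen step. The four-carbon chain C9′–C3–C2–C9 comes entirely from malate.

Assumptions:
- Dimethyl D-malate and 4-(benzyloxy)-3-hydroxybenzaldehyde are purchased.
- The 1,2-trans isomer is the thermodynamic one, because the C1 aryl is pseudo-axial to avoid the peri 8-OMe, so C2 can be equilibrated with DBU.

## Route

**Step 1**
Reactants: 1 dimethyl (2R)-2-hydroxybutanedioate (dimethyl D-malate); 2 3,4-dimethoxybenzaldehyde
Product: 3 dimethyl (2R)-3-[(3,4-dimethoxyphenyl)(hydroxy)methyl]-2-hydroxybutanedioate (diastereomer mixture at the two new centres)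
Conditions: LDA (2.2 equiv), THF, –78 °C; then 2; NH4Cl work-up
Reagents that add atoms: none
Why: Seebach-type dianion aldol at the CH2 α to the C4 ester, with the alkoxide preserving the C2–O stereocentre. The two new centres are destroyed in Step 2, so their ratio is irrelevant.

**Step 2**
Reactants: 3
Product: 4 dimethyl (2R,3E)-3-(3,4-dimethoxybenzylidene)-2-hydroxybutanedioate
Conditions: TsOH·H2O (cat.), PhMe, 80 °C, Dean–Stark; separate the minor Z isomer by chromatography
Reagents that add atoms: none
Why: Acid-catalysed E1 dehydration of the electron-rich benzylic alcohol avoids base, so the α-hydroxy ester centre is not epimerised. The thermodynamic trisubstituted cinnamate has Ar′ cis to the CH(OH)CO2Me arm (Z-allylic for the Claisen step).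

**Step 3**
Reactants: 4; 5 4-(benzyloxy)-3-hydroxybenzaldehyde
Product: 6 dimethyl (2S,3E)-2-[2-(benzyloxy)-5-formylphenoxy]-3-(3,4-dimethoxybenzylidene)butanedioate
Conditions: PPh3, DIAD, THF, 0 °C → rt
Reagents that add atoms: none
Why: Mitsunobu etherification (SN2) of the α-hydroxy ester by the acidic phenol inverts the centre from R to S, which is the enantiomer the chair analysis in Step 4 requires.

**Step 4**
Reactants: 6
Product: 7 dimethyl (Z)-2-[(S)-(3-benzyloxy-6-formyl-2-hydroxyphenyl)(3,4-dimethoxyphenyl)methyl]but-2-enedioate. It may partly cyclise to the dihydrocoumarin, which converges in Step 6.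
Conditions: PhNEt2 (or o-dichlorobenzene), 190 °C, sealed tube or microwave, 2 h, Ar
Reagents that add atoms: none
Why: Aromatic Claisen [3,3] rearrangement. C4 of the arene carries OBn, so the new C–C bond goes to C2 of the arene (future C8a), and the phenol re-forms by tautomerisation. In the suprafacial chair transition state the ester on Cα is equatorial and the Z-Ar′ is axial, so the (S)-ether gives the (S)-diarylmethine, which is C1 of the target.

**Step 5**
Reactants: 7
Product: 8 dimethyl 2-[(3-benzyloxy-6-formyl-2-hydroxyphenyl)(3,4-dimethoxyphenyl)methyl]butanedioate (C1 as in target; C2 unresolved)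
Conditions: H2 (1 atm), 5% Pd/C(en), EtOAc, rt
Reagents that add atoms: none
Why: Chemoselective hydrogenation of the electron-poor alkene, with the ethylenediamine-modified Pd leaving the benzyl ether intact. This removes the vinylogously acidic C1–H before any base is used, so C1 cannot racemise. C2 is set only substrate-biased here and is corrected in Step 8.

**Step 6**
Reactants: 8; 9 iodomethane
Product: 10 dimethyl 2-[(3-benzyloxy-6-formyl-2-methoxyphenyl)(3,4-dimethoxyphenyl)methyl]butanedioate
Conditions: K2CO3, MeI, DMF/MeOH (9:1), rt
Reagents that add atoms: MeI, CI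
Why: Williamson O-methylation of the C8 phenol. The MeOH co-solvent reopens any dihydrocoumarin as the methyl ester, and the benzhydryl C1–H is no longer acidic.

**Step 7**
Reactants: 10
Product: 11 dimethyl 7-(benzyloxy)-4-hydroxy-1-(3,4-dimethoxyphenyl)-8-methoxy-1,2,3,4-tetrahydronaphthalene-2,3-dicarboxylate (C1 as in target; other centres unresolved)
Conditions: LiHMDS (1.1 equiv), THF, –78 → –30 °C; NH4Cl
Reagents that add atoms: none
Why: Intramolecular aldol reaction. The kinetic enolate forms at the unhindered C3H2 and closes onto the aryl aldehyde (6-(enolexo)-exo-trig) to form ring B, and the C3/C4 centres are removed in Step 8.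

**Step 8**
Reactants: 11
Product: 12 dimethyl (1S,2R)-7-(benzyloxy)-1-(3,4-dimethoxyphenyl)-8-methoxy-1,2-dihydronaphthalene-2,3-dicarboxylate
Conditions: 1) MsCl, Et3N, CH2Cl2, 0 °C; 2) DBU, CH2Cl2, rt, Ar
Reagents that add atoms: none
Why: E1cB elimination of the mesylate gives the styrenyl enoate C3=C4, which is stabilised by the p-OBn donor. DBU then equilibrates the ester-α, allylic C2–H to the trans (pseudo-diaxial) isomer, which sets C2 relative to C1 and leaves C1 untouched.

**Step 9**
Reactants: 12
Product: 13 [(1S,2R)-7-benzyloxy-1-(3,4-dimethoxyphenyl)-8-methoxy-1,2-dihydronaphthalene-2,3-diyl]dimethanol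
Conditions: DIBAL-H (5 equiv), CH2Cl2, –78 → 0 °C
Reagents that add atoms: none
Why: Hydride reduction of both esters to primary alcohols. There is no stereochemical change, and the aryl ethers and the alkene are untouched.

**Step 10**
Reactants: 13
Product: 14 (1S,2R)-7-(benzyloxy)-1-(3,4-dimethoxyphenyl)-2-(hydroxymethyl)-8-methoxy-1,2-dihydronaphthalene-3-carbaldehyde
Conditions: activated MnO2 (20 equiv), CH2Cl2, rt
Reagents that add atoms: none
Why: MnO2 oxidises only the allylic, styrenyl C9′-OH. The homoallylic C9-OH is inert, so the enal forms without touching the stereocentres.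

**Step 11**
Reactants: 14
Product: 15 vitekwangin B (target)
Conditions: BCl3 (3 equiv), pentamethylbenzene (3 equiv), CH2Cl2, –78 °C; then MeOH, NaHCO3
Reagents that add atoms: none
Why: Aryl benzyl ether cleavage by BCl3, with a cation scavenger to prevent Friedel–Crafts benzylation. The methyl ethers, the enal and the primary alcohol survive at –78 °C, and no stereocentre is involved.

## Compound list
1 | dimethyl (2R)-2-hydroxybutanedioate (dimethyl D-malate) | COC(=O)C[C@@H](O)C(=O)OC | starting material
2 | 3,4-dimethoxybenzaldehyde | COc1ccc(C=O)cc1OC | starting material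
3 | aldol adduct (new centres undefined) | COC(=O)C(C(O)c1ccc(OC)c(OC)c1)[C@@H](O)C(=O)OC | intermediate
4 | dimethyl (2R,3E)-3-(3,4-dimethoxybenzylidene)-2-hydroxybutanedioate | COC(=O)[C@H](O)/C(=C\c1ccc(OC)c(OC)c1)C(=O)OC | intermediate
5 | 4-(benzyloxy)-3-hydroxybenzaldehyde | O=Cc1ccc(OCc2ccccc2)c(O)c1 | starting material
6 | aryl ether (2S,3E) | COC(=O)[C@@H](Oc1cc(C=O)ccc1OCc1ccccc1)/C(=C\c1ccc(OC)c(OC)c1)C(=O)OC | intermediate
7 | Claisen product (Z)-diester, free C8-OH | COc1ccc([C@H](C(\C(=O)OC)=C\C(=O)OC)c2c(C=O)ccc(OCc3ccccc3)c2O)cc1OC | intermediate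
8 | saturated diester (C2 unresolved) | COc1ccc([C@H](C(C(=O)OC)CC(=O)OC)c2c(C=O)ccc(OCc3ccccc3)c2O)cc1OC | intermediate
9 | iodomethane | CI | starting material (reagent)
10 | C8-OMe diester aldehyde | COc1ccc([C@H](C(C(=O)OC)CC(=O)OC)c2c(C=O)ccc(OCc3ccccc3)c2OC)cc1OC | intermediate
11 | β-hydroxy tetralin diester (C1 defined only) | COc1ccc([C@H]2c3c(ccc(OCc4ccccc4)c3OC)C(O)C(C(=O)OC)C2C(=O)OC)cc1OC | intermediate
12 | (1S,2R)-dihydronaphthalene diester | COc1ccc([C@H]2c3c(ccc(OCc4ccccc4)c3OC)C=C(C(=O)OC)[C@@H]2C(=O)OC)cc1OC | intermediate
13 | (1S,2R)-diol | COc1ccc([C@H]2c3c(ccc(OCc4ccccc4)c3OC)C=C(CO)[C@@H]2CO)cc1OC | intermediate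
14 | (1S,2R)-7-O-benzyl enal | COc1ccc([C@H]2c3c(ccc(OCc4ccccc4)c3OC)C=C(C=O)[C@@H]2CO)cc1OC | intermediate
15 | vitekwangin B | COc1ccc([C@H]2c3c(ccc(O)c3OC)C=C(C=O)[C@@H]2CO)cc1OC | target

## Totals
Total steps: 11. Longest linear sequence: 11, from dimethyl D-malate; compounds 2 and 5 are purchased partners.

## Three steps most likely to fail
1. **Step 4 (Claisen).** The reaction site is hindered (ortho to CHO), it needs high temperature, and a boat transition state or Z/E leakage would erode ee.
   - Fallback (different approach): form C1–C8a by directed ortho-metalation of an acetal-protected 3-methoxy-4-benzyloxybenzaldehyde. Add the aryllithium 1,4 to the O-silylated malate arylidene, with 1,2-induction from the α-OSiR3 centre, then remove the α-oxygen by Barton–McCombie deoxygenation.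
2. **Step 7 (aldol cyclisation).** Amide base may add to the aldehyde, or the C2 enolate may close a five-membered ring.
   - Fallback (different approach): use 2-(benzyloxy)phenol as the Claisen partner, so the arene carries no CHO. After Step 5, hydrolyse the C3-side ester selectively and close ring B by intramolecular Friedel–Crafts acylation at C4a to the 4-tetralone. Then reduce the ketone and dehydrate, install C9′ by Vilsmeier formylation of the resulting dihydronaphthalene, and finish as before.
3. **Step 5 (chemoselective hydrogenation).** Over-reduction of the ArCHO or debenzylation would give the wrong product.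
   - Fallback (different approach): carry the aldehyde as its dimethyl acetal from the start, using the acetal of 5. Reduce the fumarate/maleate by Mg/MeOH conjugate reduction, then unmask the aldehyde with mild acid just before the aldol step.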